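The depside is cut at the bond between C1 of ring A and the ester carbonyl carbon. The key step adds a 2,4-dimethoxy-6-methylphenyl Grignard reagent to the carbonyl carbon of a five-membered cyclic carbonate that bridges O4 and O5 of ring B. It exploits the catechol pair O4/O5 of ring B: ring opening expels the more acidic O4 (para to the ring-B carboxyl), so one operation forms the aryl–carbonyl bond, leaves the ester on O5 and frees the 4-OH. The precursor is an aldehyde-free benzodioxol-2-one; both formyl groups enter afterwards, ortho to the phenols, and a benzyl ester is removed last.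

Key step: step 5

Remark: the target has no stereogenic element, so it is one achiral compound and no stereocontrol is needed.

Step 1
Reactants: 1 orsellinic acid (2,4-dihydroxy-6-methylbenzoic acid)
Product: 2 benzyl 2,4-dihydroxy-6-methylbenzoate
Conditions: BnBr (1.05 equiv), KHCO3, DMF, rt
Reagents that add atoms: benzyl bromide, BrCc1ccccc1
Why: Carboxylate O-alkylation (SN2): bicarbonate deprotonates only the carboxylic acid, so benzyl bromide should esterify it and leave both phenols free.

Step 2
Reactants: 2 benzyl 2,4-dihydroxy-6-methylbenzoate
Product: 4 benzyl 2,4,5-trihydroxy-6-methylbenzoate, via potassium aryl sulfate 3 (not isolated)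
Conditions: K2S2O8, 2 M NaOH/pyridine, 0 °C to rt; then HCl (pH 1), Na2SO3, 70 °C
Reagents that add atoms: potassium persulfate, [K+].[K+].[O-]S(=O)(=O)OOS(=O)(=O)[O-]
Why: Elbs persulfate oxidation: the phenoxide of 2 attacks the peroxide oxygen through C5, the only free position para to an oxido group, and acid hydrolysis of the aryl sulfate should give the 5-phenol, while the hindered ortho-oxido benzoate ester should resist the cold alkali.

Step 3
Reactants: 4 benzyl 2,4,5-trihydroxy-6-methylbenzoate
Product: 5 benzyl 6-hydroxy-4-methyl-2-oxo-1,3-benzodioxole-5-carboxylate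
Conditions: CDI (1.1 equiv), THF, 0 °C to rt, argon
Reagents that add atoms: 1,1'-carbonyldiimidazole, O=C(n1ccnc1)n1ccnc1
Why: Carbonylation of a catechol with CDI: only O4 and O5 are adjacent, so the five-membered cyclic carbonate should close there, while the 2-OH, hydrogen-bonded to the ester, stays free.

Step 4
Reactants: 6 3,5-dimethoxytoluene
Product: 7 1-bromo-2,4-dimethoxy-6-methylbenzene
Conditions: NBS (1.0 equiv), MeCN, 0 °C to rt
Reagents that add atoms: N-bromosuccinimide, O=C1CCC(=O)N1Br
Why: Electrophilic aromatic bromination: NBS should attack the position ortho to the methyl group and para to a methoxy group and not the hindered site between the two methoxy groups, and the two such positions are equivalent by symmetry.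

Step 5
Reactants: 7 1-bromo-2,4-dimethoxy-6-methylbenzene; 5 benzyl 6-hydroxy-4-methyl-2-oxo-1,3-benzodioxole-5-carboxylate
Product: 9 benzyl 5-[(2,4-dimethoxy-6-methylbenzoyl)oxy]-2,4-dihydroxy-6-methylbenzoate, via aryl Grignard reagent 8 (not isolated)
Conditions: 7 (2.2 equiv), Mg, THF, 50 °C; then added to 5, THF, −78 to 0 °C; aq. HCl work-up
Reagents that add atoms: none
Why: Grignard acylation by a carbonate (nucleophilic acyl substitution): the first equivalent of 8 deprotonates the 6-OH of 5, the second adds to the carbonate carbonyl, and the tetrahedral magnesium hemi-orthoester collapses to the aryl ester. The closest known reaction type is ester synthesis from aryl Grignard reagents and carbonates or chloroformates. No ring is closed (the dioxolone ring is opened) and no stereocentre is formed. The step needs regioselective C–O cleavage, mono-addition and chemoselectivity over the benzyl ester: the oxygen that leaves is the one para to the ester group (ring-B O4), the better phenoxide leaving group, whereas O5 is para to the magnesium oxido group and ortho to methyl, so the acyl group should stay on O5. The new ester is flanked by OMe and Me on ring A, which should block a second addition, and the benzyl ester is shielded by its ortho methyl group and ortho magnesium phenoxide.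

Step 6
Reactants: 9 benzyl 5-[(2,4-dimethoxy-6-methylbenzoyl)oxy]-2,4-dihydroxy-6-methylbenzoate
Product: 10 benzyl 2,4-dihydroxy-5-[(2-hydroxy-4-methoxy-6-methylbenzoyl)oxy]-6-methylbenzoate
Conditions: BCl3 (4 equiv), CH2Cl2, −78 to 0 °C; then H2O
Reagents that add atoms: none
Why: Chelation-assisted ortho-demethylation with BCl3: boron bridges the depside carbonyl and the ortho methoxy group so that chloride removes that methyl only, the 4-methoxy group having no ortho carbonyl at this stage, and at 0 °C or below the benzyl ester is expected to survive.

Step 7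
Reactants: 10 benzyl 2,4-dihydroxy-5-[(2-hydroxy-4-methoxy-6-methylbenzoyl)oxy]-6-methylbenzoate
Product: 11 benzyl 3-formyl-5-[(3-formyl-2-hydroxy-4-methoxy-6-methylbenzoyl)oxy]-2,4-dihydroxy-6-methylbenzoate
Conditions: MgCl2, Et3N, (CH2O)n (excess), MeCN, reflux; then 1 M HCl
Reagents that add atoms: paraformaldehyde (formaldehyde units), C=O
Why: Casnati–Skattebøl ortho-formylation (magnesium phenoxide-templated hydroxymethylation, then hydride transfer to formaldehyde): it is specific for positions ortho to a phenolic OH, and the only such free positions are C3 of ring A and C3 of ring B, so both formyl groups should enter in one operation while C5 of ring A (para to OH) stays untouched.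

Step 8
Reactants: 11 benzyl 3-formyl-5-[(3-formyl-2-hydroxy-4-methoxy-6-methylbenzoyl)oxy]-2,4-dihydroxy-6-methylbenzoate
Product: 12 target
Conditions: H2 (1 atm), 10% Pd/C, EtOAc, rt, stopped after one equivalent of H2
Reagents that add atoms: none
Why: Hydrogenolysis of the benzyl ester over Pd/C: the benzylic C–O bond should be cleaved well before the two hydrogen-bonded salicylaldehyde-type formyl groups or the depside ester react.

Compound list
1 | orsellinic acid (2,4-dihydroxy-6-methylbenzoic acid) | Cc1cc(O)cc(O)c1C(=O)O | starting material
2 | benzyl 2,4-dihydroxy-6-methylbenzoate | Cc1cc(O)cc(O)c1C(=O)OCc1ccccc1 | intermediate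
3 | potassium 3-(benzyloxycarbonyl)-4,6-dihydroxy-2-methylphenyl sulfate | Cc1c(OS(=O)(=O)[O-])c(O)cc(O)c1C(=O)OCc1ccccc1.[K+] | intermediate
4 | benzyl 2,4,5-trihydroxy-6-methylbenzoate | Cc1c(O)c(O)cc(O)c1C(=O)OCc1ccccc1 | intermediate
5 | benzyl 6-hydroxy-4-methyl-2-oxo-1,3-benzodioxole-5-carboxylate | Cc1c2OC(=O)Oc2cc(O)c1C(=O)OCc1ccccc1 | intermediate
6 | 3,5-dimethoxytoluene | COc1cc(C)cc(OC)c1 | starting material
7 | 1-bromo-2,4-dimethoxy-6-methylbenzene | COc1cc(C)c(Br)c(OC)c1 | intermediate
8 | (2,4-dimethoxy-6-methylphenyl)magnesium bromide | COc1cc(C)c([Mg]Br)c(OC)c1 | intermediate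
9 | benzyl 5-[(2,4-dimethoxy-6-methylbenzoyl)oxy]-2,4-dihydroxy-6-methylbenzoate | COc1cc(C)c(C(=O)Oc2c(C)c(C(=O)OCc3ccccc3)c(O)cc2O)c(OC)c1 | intermediate
10 | benzyl 2,4-dihydroxy-5-[(2-hydroxy-4-methoxy-6-methylbenzoyl)oxy]-6-methylbenzoate | COc1cc(C)c(C(=O)Oc2c(C)c(C(=O)OCc3ccccc3)c(O)cc2O)c(O)c1 | intermediate
11 | benzyl 3-formyl-5-[(3-formyl-2-hydroxy-4-methoxy-6-methylbenzoyl)oxy]-2,4-dihydroxy-6-methylbenzoate | COc1cc(C)c(C(=O)Oc2c(C)c(C(=O)OCc3ccccc3)c(O)c(C=O)c2O)c(O)c1C=O | intermediate
12 | 3-formyl-5-[(3-formyl-2-hydroxy-4-methoxy-6-methylbenzoyl)oxy]-2,4-dihydroxy-6-methylbenzoic acid | COc1cc(C)c(C(=O)Oc2c(C)c(C(=O)O)c(O)c(C=O)c2O)c(O)c1C=O | target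

Total step count: 8
Longest linear sequence: 7 steps (steps 1, 2, 3, 5, 6, 7, 8)

Steps most likely to fail

Step 7. The second formylation may stall, the electron-rich rings may condense with formaldehyde to diarylmethanes, or the basic medium may shift or cleave the depside acyl group. Fallback: starting from 10, a Rieche formylation (Cl2CHOMe, TiCl4, CH2Cl2, −10 to 0 °C, then aqueous hydrolysis) replaces the magnesium-templated process by a titanium phenoxide-directed electrophilic formylation under acidic conditions and comes back to the route at 11; no new isolable compound is made.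

Step 6. The benzyl ester may be cleaved alongside the methyl ether, or the demethylation may stay incomplete at the low temperature that spares the ester. Fallback: starting from 9, BCl3 is used in excess at 0 °C to rt until both the ortho methyl ether and the benzyl ester are gone, giving 2,4-dihydroxy-5-[(2-hydroxy-4-methoxy-6-methylbenzoyl)oxy]-6-methylbenzoic acid F1. The carboxylic acid is then benzylated again chemoselectively (BnBr, KHCO3, DMF, as in step 1), which comes back to the route at 10.

Step 5. The tetrahedral intermediate may open towards the wrong oxygen, or the Grignard reagent may add a second time or attack the benzyl ester. Fallback: starting from 5, the aryl nucleophile is replaced by a dearomatised ring-A equivalent. 3-Methoxy-5-methylcyclohex-2-en-1-one F2 (racemic; from commercial 5-methylcyclohexane-1,3-dione, MeOH, TsOH) is converted into its kinetic lithium enolate (LDA, THF, −78 °C, 3 equiv). The enolate is C-acylated by carbonate 5 in a Claisen-type reaction to give benzyl 2,4-dihydroxy-5-[(4-methoxy-6-methyl-2-oxocyclohex-3-ene-1-carbonyl)oxy]-6-methylbenzoate F3. Dehydrogenation with DDQ (dioxane, 80 °C) aromatises the ring and comes back to the route at 10, with the 2-OH and 4-OMe of ring A already differentiated, so step 6 is not needed.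

Further compounds
F0 | step 7 | none | none
F1 | step 6 | 2,4-dihydroxy-5-[(2-hydroxy-4-methoxy-6-methylbenzoyl)oxy]-6-methylbenzoic acid | COc1cc(C)c(C(=O)Oc2c(C)c(C(=O)O)c(O)cc2O)c(O)c1
F2 | step 5 | 3-methoxy-5-methylcyclohex-2-en-1-one (racemic) | COC1=CC(=O)CC(C)C1
F3 | step 5 | benzyl 2,4-dihydroxy-5-[(4-methoxy-6-methyl-2-oxocyclohex-3-ene-1-carbonyl)oxy]-6-methylbenzoate (racemic, stereocentres lost on aromatisation) | COC1=CC(=O)C(C(=O)Oc2c(C)c(C(=O)OCc3ccccc3)c(O)cc2O)C(C)C1
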